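## Structural features

The target is 4-bromo-2-[(1R,2R,3E)-3-(bromomethylidene)-1,2-dimethylcyclopentyl]-5-methylphenol: a benzene ring (C1 OH, C4 Br, C5 CH3) joined through C2 to the quaternary carbon C1′ of a cyclopentane (ring A, C1′–C5′). C1′ is an all-carbon benzylic stereocentre (aryl, CH3, C2′, C5′) and stands directly next to C2′, a methine that carries the second methyl group; the two methyl groups are trans, so the C2′ methyl is cis to the aryl group. C3′ bears an exocyclic bromomethylidene carbon (C6′) of E geometry, with bromine syn to C4′H2 and anti to C2′. Fragile groups are the alkenyl bromide (strong base, low-valent metals, E/Z drift), the aryl bromide (halogen–metal exchange, palladium), the exocyclic alkene (migration into the ring would erase C2′) and the free phenol, whose oxygen can add across C3′=C6′ under acid or halonium conditions. The real difficulty is the pair C1′/C2′ together with the alkene: the cis aryl/methyl arrangement is expected to be the less stable one, C2′ would be an epimerizable α-carbon in any C3′ ketone precursor, and the ring offers no polar handle to control the C3′=C6′ geometry. Two features decide the plan: the unit C2′(CH3)–C3′(=C6′) is the imprint of a vinyl group coupled to an alkyne, and the oxygen on C1 lies five bonds from the C2′ methyl carbon (O–C1–C2–C1′–C2′–CH3). The key step therefore uses the phenol oxygen as an anchor for titanium while ring A is closed between C2′ and C3′.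

## Logic of the disconnections

16 ⇒ 13. The C6′–Br bond is cut and replaced by C6′–Si. The E bromoalkene cannot pass through an organometallic ring closure, whereas silicon can and marks C6′ with the same geometry. The demand on the forward step is ipso substitution at C6′ with retention, with no attack on the arene and no participation of the phenol oxygen, which is why 14 and 15 are passed through.

13 ⇒ 10 (key disconnection). The ring bond C2′–C3′ is cut, together with the C6′–H bond and one C–H bond of the C2′ methyl group. In one sentence: ring A is made by a titanium-mediated reductive cyclization of 10 held on the metal through its own aryloxide (11 → 12). The gain is that the ring, the C2′ stereocentre and the alkene geometry all disappear, leaving an open chain with one stereocentre. The demand is delivery of the titanium-bound CH2 to the face of the forming ring that carries the aryl group, and syn addition across the alkyne.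

10 ⇒ 9. The phenol O–CH2 (acetal) bond is cut. The oxygen must be free for the key step but masked while an organomagnesium reagent is used. The demand is acetal cleavage that leaves the alkynylsilane and the vinyl group alone.

9 ⇒ 6 + 7 (through 8). The C1′–C5′ bond is cut with allylic transposition. C1′ is the one stereocentre the key step cannot set, and an enantioselective SN2′ substitution creates it together with the vinyl group that the key step needs. The gain is an achiral allylic phosphate and a four-carbon bromide. The demand is γ-selectivity and enantioface selection at a hindered Z-trisubstituted alkene.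

6 ⇒ 5 ⇒ 4 ⇒ 3. The P–O bond, the phenol O–CH2 bond and the two carbinol C–H bonds are cut in turn. The Z alkene of 4 is stored in the lactone ring of 3, so no olefination with E/Z control is needed. The demands are 1,2-reduction without conjugate reduction and alkylation of the phenol oxygen only.

3 ⇒ 1 + 2. The arene C2–C bond (to the future C1′) and the lactone C–O bond are cut. This places the future C1′ ortho to oxygen and para to the methyl group on a commercial phenol that already carries the aryl bromine. The demand is ring closure at the unhindered ortho position.

## Other disconnections considered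

Alternative 1: (the first that comes to mind) Cut C3′=C6′, C2′–CH3 and arene C2–C1′. Forward: asymmetric conjugate addition of an arylboron reagent to a five-membered β-methyl enone would give ketone A1, enolate methylation would give A2, and a bromomethylene ylide would finish the route. Grounds for preferring the chosen plan:
- The enolate of A1 should form away from the quaternary carbon, so methylation at the required α-carbon needs blocking steps.
- C2′ in A2 is α to a carbonyl, and equilibration is expected to put the methyl trans to the aryl, the opposite of the target; the basic olefination invites exactly that.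
- Bromomethylenation of a hindered ketone offers no control of E/Z geometry.
- The three hard elements are thus left to three separate, uncontrolled steps.

Alternative 2: Cut C2′–C3′ as the terminus of a 1,2-shift (strain release). Forward: ethynylcyclobutanol A3 is activated at the alkyne by an electrophilic bromine source; the more substituted ring carbon (future C2′) migrates anti to bromine with retention, and the four-membered ring expands to bromomethylidene cyclopentanone A4 with bromine already syn to the future C4′. Grounds for preferring the chosen plan:
- A4 carries a carbonyl at C4′ that the target lacks, and its removal from a bromo-enone needs several redox steps that threaten the bromoalkene (reduction, allylic transposition).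
- A3 needs a cyclobutanone with the quaternary centre and the cis aryl/methyl pair as one enantiomer, which is no shorter to make than 10.
- The methine of that cyclobutanone is again α to a ketone.

Alternative 3: Cut C3′–C4′. Forward: the primary iodide A5 is converted into an alkylzinc–copper reagent, which adds 5-exo-dig and syn across the terminal alkyne; bromination of the alkenylcopper with retention places bromine syn to C4′. Grounds for preferring the chosen plan:
- Ring and alkene geometry are solved, but neither stereocentre is.
- The C1′/C2′ pair must be set earlier on an open chain, for example by an ester enolate Claisen rearrangement that needs a stoichiometric external chiral controller to be enantioselective.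
- Several functional group changes then follow to reach A5, so the difficulty is spread over two hard steps and a longer sequence.
- The acidic alkyne C–H may quench the organometallic.

Key step: step 7

Assumption: the sense of induction in the copper-catalysed allylic substitution (step 5) is set by the ligand enantiomer, and the enantiomer that delivers the 3R product 9 is used; 1, 2 and 7 are taken as commercial.

## Steps

Step 1
Reactants: 1 4-bromo-3-methylphenol; 2 ethyl acetoacetate (ethyl 3-oxobutanoate)
Product: 3 6-bromo-4,7-dimethyl-2H-chromen-2-one
Conditions: MeSO3H (solvent), 25 → 60 °C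
Reagents that add atoms: none
Why: Pechmann condensation (transesterification, intramolecular Friedel–Crafts hydroxyalkylation, dehydration); the ring should close at the arene position ortho to OH and para to CH3, the less hindered and more activated ortho site, which fixes the 6-bromo-4,7-dimethyl pattern. No stereocentre is formed.

Step 2
Reactants: 3 6-bromo-4,7-dimethyl-2H-chromen-2-one
Product: 4 (2Z)-3-(5-bromo-2-hydroxy-4-methylphenyl)but-2-en-1-ol
Conditions: i-Bu2AlH (3.5 equiv), CH2Cl2, −78 → 0 °C; aq. potassium sodium tartrate (KNaC4H4O6) work-up
Reagents that add atoms: none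
Why: Aluminium hydride 1,2-reduction of the lactone carbonyl to the primary allylic alcohol; the Z geometry is inherited from the ring, and the aryl bromide is inert to i-Bu2AlH at low temperature. The non-acidic work-up should avoid cyclodehydration to a chromene.

Step 3
Reactants: 4 (2Z)-3-(5-bromo-2-hydroxy-4-methylphenyl)but-2-en-1-ol
Product: 5 (2Z)-3-[5-bromo-2-(methoxymethoxy)-4-methylphenyl]but-2-en-1-ol
Conditions: MOMCl (1.1 equiv), K2CO3 (1.5 equiv), acetone, 0 → 25 °C
Reagents that add atoms: chloromethyl methyl ether, COCCl
Why: Williamson-type O-alkylation; K2CO3 deprotonates only the phenol, so the allylic alcohol should stay free for the next step.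

Step 4
Reactants: 5 (2Z)-3-[5-bromo-2-(methoxymethoxy)-4-methylphenyl]but-2-en-1-ol
Product: 6 (2Z)-3-[5-bromo-2-(methoxymethoxy)-4-methylphenyl]but-2-en-1-yl diethyl phosphate
Conditions: ClP(O)(OEt)2 (1.3 equiv), Et3N (2 equiv), DMAP (cat.), CH2Cl2, 0 °C
Reagents that add atoms: diethyl chlorophosphate, CCOP(=O)(Cl)OCC
Why: Phosphorylation of a primary allylic alcohol; the phosphate is the standard leaving group for copper-catalysed SN2′ substitution and should not transpose at 0 °C.

Step 5
Reactants: 6 (2Z)-3-[5-bromo-2-(methoxymethoxy)-4-methylphenyl]but-2-en-1-yl diethyl phosphate; 7 (4-bromobut-1-yn-1-yl)trimethylsilane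
Product: 9 1-bromo-4-(methoxymethoxy)-2-methyl-5-[(3R)-3-methyl-7-(trimethylsilyl)hept-1-en-6-yn-3-yl]benzene, via organomagnesium bromide 8 (not isolated)
Conditions: 7, Mg, Et2O, 25 °C; then slow addition to 6, Cu(OTf)2 (2 mol %), chiral hydroxyalkyl imidazolinium salt (N-heterocyclic carbene precursor, 3 mol %), CH2Cl2, −78 °C
Reagents that add atoms: none
Why: Copper-catalysed enantioselective allylic alkylation (SN2′) of a γ,γ-disubstituted allylic phosphate with a Grignard reagent: oxidative addition anti to the phosphate gives an allyl species of trivalent copper, and reductive elimination at the γ-carbon creates the quaternary stereocentre and the vinyl group at once. The chiral carbene ligand selects the alkene face (enantiomer chosen for 3R), and the single Z geometry from the lactone gives one substrate geometry; the aryl bromide and the silylalkyne should be untouched at −78 °C.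

Step 6
Reactants: 9 1-bromo-4-(methoxymethoxy)-2-methyl-5-[(3R)-3-methyl-7-(trimethylsilyl)hept-1-en-6-yn-3-yl]benzene
Product: 10 4-bromo-5-methyl-2-[(3R)-3-methyl-7-(trimethylsilyl)hept-1-en-6-yn-3-yl]phenol
Conditions: HCl (cat., 2 M in MeOH), MeOH, 40 °C
Reagents that add atoms: none
Why: Acid-catalysed acetal exchange removes the methoxymethyl group; the alkynylsilane and the terminal alkene should tolerate dilute methanolic acid, and the quaternary stereocentre cannot epimerize.

Step 7
Reactants: 10 4-bromo-5-methyl-2-[(3R)-3-methyl-7-(trimethylsilyl)hept-1-en-6-yn-3-yl]phenol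
Product: 13 4-bromo-2-{(1R,2R,3E)-1,2-dimethyl-3-[(trimethylsilyl)methylidene]cyclopentyl}-5-methylphenol, via titanium aryloxide 11 (not isolated), via titanacyclopentene 12 (not isolated)
Conditions: Ti(OiPr)4 (1.05 equiv), toluene, 25 °C, then evaporation (removes i-PrOH); i-PrMgCl (2.1 equiv), Et2O, −78 → −30 °C; then H2O, cold 1 M HCl
Reagents that add atoms: none
Why: The closest known reaction type is the titanium alkoxide-mediated reductive cyclization of 7-silyl 1,6-enynes (low-valent titanium from a titanium tetra-alkoxide and i-PrMgCl), run here on the substrate's own titanium aryloxide in the manner of alkoxide-directed metallacycle couplings. Ligand exchange gives 11; two equivalents of i-PrMgCl reduce it, with loss of propane and propene, to divalent titanium that is still bound to the arene oxygen and complexes the silylalkyne. The vinyl group then inserts into the Ti–C bond at the internal alkyne carbon, so the cyclopentane closes in a 5-exo mode by the C2′–C3′ bond and the terminal CH2 becomes bound to titanium in 12. C2′ is the only new stereocentre and is controlled by the Ti–O anchor: titanium is held by the oxygen on arene C1 and by both carbons of the metallacycle, which should be possible only if the CH2–Ti arm on C2′ and the aryl group on C1′ lie on the same face of the new ring, so the future methyl ends cis to the aryl (2′R from 1′R), against the steric preference expected for an untethered cyclization. The alkene geometry follows from the mechanism: the new C–C bond and the Ti–C6′ bond are formed syn, silicon stays on the carbon bound to titanium (set by the tether length and usual for silylalkynes), and protonolysis of both Ti–C bonds with retention gives the methyl group and the E vinylsilane with silicon syn to C4′. The selectivities needed are facial selectivity (Ti–O anchor), complexation of the alkyne before the alkene (silylalkynes bind low-valent titanium first) and survival of the aryl bromide (no exchange with i-PrMgCl or low-valent titanium alkoxides is expected at or below −30 °C).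

Step 8
Reactants: 13 4-bromo-2-{(1R,2R,3E)-1,2-dimethyl-3-[(trimethylsilyl)methylidene]cyclopentyl}-5-methylphenol
Product: 16 4-bromo-2-[(1R,2R,3E)-3-(bromomethylidene)-1,2-dimethylcyclopentyl]-5-methylphenol, via aryl trimethylsilyl ether 14 (not isolated), via bromoalkene silyl ether 15 (not isolated)
Conditions: TMSCl (1.2 equiv), Et3N (1.5 equiv), CH2Cl2, 0 °C, filter and evaporate; NBS (1.1 equiv), MeCN, −20 → 0 °C, dark; then K2CO3 (cat.), MeOH, 25 °C
Reagents that add atoms: N-bromosuccinimide, O=C1CCC(=O)N1Br
Why: Electrophilic ipso-bromodesilylation of a vinylsilane: bromine adds to C6′, the β-silyl cation at C3′ rotates by the shorter path until C–Si is aligned and loses silicon, so bromine takes the place of silicon with retention (E); the polar solvent without free bromide disfavours the addition–elimination path that would invert. Transient O-silylation keeps the phenol oxygen from adding to the cation and damps the only open activated arene position; methanolysis then frees the phenol, and no stereocentre is touched.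

## Compound list

1 | 4-bromo-3-methylphenol | Cc1cc(O)ccc1Br | starting material
2 | ethyl acetoacetate (ethyl 3-oxobutanoate) | CCOC(=O)CC(C)=O | starting material
3 | 6-bromo-4,7-dimethyl-2H-chromen-2-one | Cc1cc2OC(=O)C=C(C)c2cc1Br | intermediate
4 | (2Z)-3-(5-bromo-2-hydroxy-4-methylphenyl)but-2-en-1-ol | Cc1cc(O)c(/C(C)=C\CO)cc1Br | intermediate
5 | (2Z)-3-[5-bromo-2-(methoxymethoxy)-4-methylphenyl]but-2-en-1-ol | Cc1cc(OCOC)c(/C(C)=C\CO)cc1Br | intermediate
6 | (2Z)-3-[5-bromo-2-(methoxymethoxy)-4-methylphenyl]but-2-en-1-yl diethyl phosphate | Cc1cc(OCOC)c(/C(C)=C\COP(=O)(OCC)OCC)cc1Br | intermediate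
7 | (4-bromobut-1-yn-1-yl)trimethylsilane | C[Si](C)(C)C#CCCBr | starting material
8 | [4-(trimethylsilyl)but-3-yn-1-yl]magnesium bromide | C[Si](C)(C)C#CCC[Mg]Br | intermediate
9 | 1-bromo-4-(methoxymethoxy)-2-methyl-5-[(3R)-3-methyl-7-(trimethylsilyl)hept-1-en-6-yn-3-yl]benzene | C=C[C@@](C)(CCC#C[Si](C)(C)C)c1cc(Br)c(C)cc1OCOC | intermediate
10 | 4-bromo-5-methyl-2-[(3R)-3-methyl-7-(trimethylsilyl)hept-1-en-6-yn-3-yl]phenol | C=C[C@@](C)(CCC#C[Si](C)(C)C)c1cc(Br)c(C)cc1O | intermediate
11 | {4-bromo-5-methyl-2-[(3R)-3-methyl-7-(trimethylsilyl)hept-1-en-6-yn-3-yl]phenoxy}tri(propan-2-yloxy)titanium | C=C[C@@](C)(CCC#C[Si](C)(C)C)c1cc(Br)c(C)cc1O[Ti](OC(C)C)(OC(C)C)OC(C)C | intermediate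
12 | aryloxide-anchored titanacyclopentene (1′R,2′R): titanium bound to the oxygen on arene C1, to one isopropoxide, to C6′ (which bears SiMe3 and is double-bonded to C3′) and to the CH2 on C2′; cyclopentane C1′–C5′ closed | Cc1cc2c(cc1Br)[C@]3(C)CCC4=C([Si](C)(C)C)[Ti](O2)(OC(C)C)C[C@H]34 | intermediate
13 | 4-bromo-2-{(1R,2R,3E)-1,2-dimethyl-3-[(trimethylsilyl)methylidene]cyclopentyl}-5-methylphenol | Cc1cc(O)c([C@]2(C)CC/C(=C\[Si](C)(C)C)[C@@H]2C)cc1Br | intermediate
14 | [4-bromo-2-{(1R,2R,3E)-1,2-dimethyl-3-[(trimethylsilyl)methylidene]cyclopentyl}-5-methylphenoxy]trimethylsilane | Cc1cc(O[Si](C)(C)C)c([C@]2(C)CC/C(=C\[Si](C)(C)C)[C@@H]2C)cc1Br | intermediate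
15 | {4-bromo-2-[(1R,2R,3E)-3-(bromomethylidene)-1,2-dimethylcyclopentyl]-5-methylphenoxy}trimethylsilane | Cc1cc(O[Si](C)(C)C)c([C@]2(C)CC/C(=C\Br)[C@@H]2C)cc1Br | intermediate
16 | 4-bromo-2-[(1R,2R,3E)-3-(bromomethylidene)-1,2-dimethylcyclopentyl]-5-methylphenol | Cc1cc(O)c([C@]2(C)CC/C(=C\Br)[C@@H]2C)cc1Br | target

## Step count and least certain steps

Total step count: 8 (steps 1–8; 8, 11, 12, 14 and 15 are not isolated).
Longest linear sequence: 8 steps from 1 (7 enters in the flask of step 5).

Step 7 (key step). What may go wrong: aryloxide and isopropoxide ligands may redistribute among titanium centres, so that the vinyl group inserts without the anchor and the facial selectivity at C2′ falls or reverses. Insertion of the hindered vinyl group next to the quaternary carbon may also be slow, so that hydrolysis returns uncyclized material. Fallback (sets out from 9, returns at 13; hydrogen is delivered to C2′ under steric control instead of carbon under tether control):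
- Pd(OAc)2 (5 mol %) with N,N′-bis(benzylidene)ethylenediamine in benzene at 60 °C should cycloisomerize 9: syn hydropalladation of the silylalkyne, 5-exo insertion of the vinyl group and β-hydride elimination from C2′, the only β-hydrogen available. This gives the cross-conjugated diene 1-bromo-4-(methoxymethoxy)-2-methyl-5-{(1R,3E)-1-methyl-2-methylidene-3-[(trimethylsilyl)methylidene]cyclopentyl}benzene F1.
- Diimide (2-nitrobenzenesulfonyl hydrazide, Et3N) should reduce only the 1,1-disubstituted C2′=CH2 bond, from the face opposite the bulky aryl group, so that the new methyl ends cis to the aryl. This gives the methoxymethyl ether of 13, F2.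
- Methanolic HCl as in step 6 then gives 13.

Step 5. What may go wrong: competing attack at the α-carbon may give the achiral linear product, or enantioface discrimination may be poor because the ortho-alkoxyaryl group on the Z alkene crowds the γ-carbon. Fallback (sets out from 1, returns at 9; the quaternary centre is made by aryl–C1′ instead of alkyl–C1′ bond formation):
- Ortho-iodination of 1 (NIS, cat. p-TsOH, MeCN) should give 4-bromo-2-iodo-5-methylphenol F3; MOMCl/K2CO3 gives the aryl iodide 1-bromo-5-iodo-4-(methoxymethoxy)-2-methylbenzene F4.
- Iodine–magnesium exchange (i-PrMgCl·LiCl, −40 °C, iodide only) and transmetalation with Et2AlCl give the arylaluminium [5-bromo-2-(methoxymethoxy)-4-methylphenyl]diethylaluminium F5.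
- Separately, monosilylation of hexa-1,5-diyne gives trimethyl(hexa-1,5-diyn-1-yl)silane F6.
- Zirconium-catalysed methylalumination of its terminal alkyne (AlMe3, Cp2ZrCl2 cat.) and trapping with paraformaldehyde give the E allylic alcohol (2E)-3-methyl-7-(trimethylsilyl)hept-2-en-6-yn-1-ol F7, and ClP(O)(OEt)2 gives its diethyl phosphate F8.
- Copper-catalysed SN2′ arylation of F8 with F5 under a chiral sulfonate-bearing N-heterocyclic carbene ligand would then give 9.

Step 8. What may go wrong: partial loss of alkene geometry through a bromonium addition–elimination path, or electrophilic attack on the arene if the silyl ether is lost early. Fallback (sets out from 13, returns at 16; the C–Br bond is made by metal-mediated exchange instead of electrophilic substitution):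
- 14, formed as in step 8, is treated with NIS in MeCN/ClCH2CN at 0 °C, a retentive iododesilylation, and desilylated at oxygen with methanol to give the alkenyl iodide 4-bromo-2-[(1R,2R,3E)-3-(iodomethylidene)-1,2-dimethylcyclopentyl]-5-methylphenol F9.
- Heating F9 with excess CuBr (monovalent copper) in DMF should exchange iodine for bromine at C6′ with retention, while the aryl bromide undergoes only degenerate exchange, and give 16.

## Further compounds

F1 | step 7 | 1-bromo-4-(methoxymethoxy)-2-methyl-5-{(1R,3E)-1-methyl-2-methylidene-3-[(trimethylsilyl)methylidene]cyclopentyl}benzene | C=C1/C(=C/[Si](C)(C)C)CC[C@@]1(C)c2cc(Br)c(C)cc2OCOC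
F2 | step 7 | 1-bromo-5-{(1R,2R,3E)-1,2-dimethyl-3-[(trimethylsilyl)methylidene]cyclopentyl}-4-(methoxymethoxy)-2-methylbenzene | Cc1cc(OCOC)c([C@]2(C)CC/C(=C\[Si](C)(C)C)[C@@H]2C)cc1Br
F3 | step 5 | 4-bromo-2-iodo-5-methylphenol | Cc1cc(O)c(I)cc1Br
F4 | step 5 | 1-bromo-5-iodo-4-(methoxymethoxy)-2-methylbenzene | Cc1cc(OCOC)c(I)cc1Br
F5 | step 5 | [5-bromo-2-(methoxymethoxy)-4-methylphenyl]diethylaluminium | CC[Al](CC)c1cc(Br)c(C)cc1OCOC
F6 | step 5 | trimethyl(hexa-1,5-diyn-1-yl)silane | C[Si](C)(C)C#CCCC#C
F7 | step 5 | (2E)-3-methyl-7-(trimethylsilyl)hept-2-en-6-yn-1-ol | C/C(=C\CO)CCC#C[Si](C)(C)C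
F8 | step 5 | (2E)-3-methyl-7-(trimethylsilyl)hept-2-en-6-yn-1-yl diethyl phosphate | C/C(=C\COP(=O)(OCC)OCC)CCC#C[Si](C)(C)C
F9 | step 8 | 4-bromo-2-[(1R,2R,3E)-3-(iodomethylidene)-1,2-dimethylcyclopentyl]-5-methylphenol | Cc1cc(O)c([C@]2(C)CC/C(=C\I)[C@@H]2C)cc1Br
A1 | alternative 1 | (3R)-3-(5-bromo-2-methoxy-4-methylphenyl)-3-methylcyclopentan-1-one | Cc1cc(OC)c([C@]2(C)CCC(=O)C2)cc1Br
A2 | alternative 1 | (2R,3R)-3-(5-bromo-2-methoxy-4-methylphenyl)-2,3-dimethylcyclopentan-1-one | Cc1cc(OC)c([C@]2(C)CCC(=O)[C@@H]2C)cc1Br
A3 | alternative 2 | (2R,3R)-3-(5-bromo-2-methoxy-4-methylphenyl)-1-ethynyl-2,3-dimethylcyclobutan-1-ol (either configuration at C1) | Cc1cc(OC)c([C@]2(C)CC(O)(C#C)[C@@H]2C)cc1Br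
A4 | alternative 2 | (2Z,3R,4R)-4-(5-bromo-2-methoxy-4-methylphenyl)-2-(bromomethylidene)-3,4-dimethylcyclopentan-1-one | Cc1cc(OC)c([C@]2(C)CC(=O)/C(=C\Br)[C@@H]2C)cc1Br
A5 | alternative 3 | 1-bromo-5-[(3S,4R)-6-iodo-3,4-dimethylhex-1-yn-4-yl]-4-methoxy-2-methylbenzene | Cc1cc(OC)c([C@](C)(CCI)[C@@H](C)C#C)cc1Br
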